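All runs are calculated for substances that don't exist, noise included.

Late in the alder run and the cedar run the readings of the complex with one exchanged showed no clear trend beyond their scatter of 1.5 percentage points, and that read level, which I called the plateau, was what I set out to reckon for the next flasks.

| flask | starting complex | incoming ligand | remark | time |
|---|---|---|---|---|
| alder | 20 mM | 30 mM | run made earlier |  |
| cedar | 20 mM | 61 mM | run made earlier |  |
| Friday's | 20 mM | 60.0 mM |  | 1.5 h |
| Tuesday's | 20 mM | 80.0 mM |  | 1.5 h |
| Wednesday's | 20 mM | 40.0 mM |  | 1.5 h |

| run | time / min | complex with one exchanged / % | starting complex / % |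
|---|---|---|---|
| alder | 10.0 | 54 | 0 |
| alder | 20.0 | 52 | 3 |
| alder | 25.0 | 49 | 1 |
| alder | 40.0 | 49 | 0 |
| alder | 50.0 | 51 | 0 |
| alder | 60.0 | 52 | 3 |
| cedar | 5.00 | 29 | 0 |
| cedar | 8.00 | 28 | 0 |
| cedar | 12.0 | 29 | 4 |
| cedar | 20.0 | 29 | 1 |
| cedar | 25.0 | 29 | 1 |
| cedar | 40.0 | 29 | 3 |
| cedar | 60.0 | 26 | 1 |

(standard deviation of a reading: 1.5 percentage points)



* which of these holds the largest part of the starting complex at the end of Friday's (starting complex / complex with three exchanged / complex with one exchanged / complex with two exchanged)
* which of these holds the largest part of the starting complex at the end of Tuesday's (starting complex / complex with three exchanged / complex with one exchanged / complex with two exchanged)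
* which of these holds the largest part of the starting complex at the end of Wednesday's (starting complex / complex with three exchanged / complex with one exchanged / complex with two exchanged)
* amount of complex with one exchanged at the end of Friday's, in percent of the starting complex charged

The start was fast. In the cedar run the starting complex read 0% at the first reading, 5.00 min, so it went at 0.200 min⁻¹ or more, as a share of its charge. Between the first and last cedar readings the complex with one exchanged lost 5.45 × 10⁻⁴ min⁻¹, slower by a factor of at least 367, and that loss stands close to the scatter. Over the 30.0 min from that last reading to the time asked, this rate is worth 1.64% of the charge.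

The plateaus were more widely apart, with a mean of 51.2% in the alder run and 28.4% in the cedar run. The charge of incoming ligand differed between them, so I took the apparent stop for a balance of forward and back steps: thermodynamic, not kinetic, control.

So I carried one number, 0.379, the fall per equivalent: the drop in the logarithm of the plateau for each equivalent of incoming ligand per starting complex. Both runs had the same charge of starting complex, so counting in equivalents was my assumption. It gave 29.0% for Friday's, 19.8% for Tuesday's and 42.3% for Wednesday's. I named the complex with one exchanged as largest on Wednesday's, where its plateau is highest, and the complex with two exchanged on the other two.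

The forecast said 29.5% for Friday's and named complex with two exchanged, complex with two exchanged and complex with two exchanged for Friday's, Tuesday's and Wednesday's, reasoning that “The third exchange appears slow”, and so it parted from me on Wednesday's.

Friday's gave 29.1% against the 29.0% from my fall of 0.379, with complex with two exchanged largest; Tuesday's gave complex with two exchanged largest, and Wednesday's complex with one exchanged, at 42.5% against my 42.3%.

    starting complex + incoming ligand ⇌ leaving ligand + complex with one exchanged (K = 131, k = 11.2 M⁻¹ s⁻¹)
    complex with one exchanged + incoming ligand ⇌ leaving ligand + complex with two exchanged (K = 2.38, k = 0.921 M⁻¹ s⁻¹)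
    complex with two exchanged + incoming ligand ⇌ leaving ligand + complex with three exchanged (K = 0.733, k = 7.33 M⁻¹ s⁻¹)
    2 starting complex → homo dimer (k = 1.38 M⁻¹ s⁻¹)
    starting complex ⇌ dormant form (K = 3.03, k = 0.262 s⁻¹)

On Friday's the half-life of the complex with one exchanged, by the forward rate of its step to the complex with two exchanged alone, was 0.53 min, far shorter than the 1.5 h of the run. Yet it stood at 29.2% after 0.750 h and 29.1% after 1.50 h.

A neighbour of Friday's charged with 12 mM of starting complex has 5.00 equivalents, for which the fall per equivalent gives 13.6%. The flask gave 14.4%.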